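**Retrosynthetic overview**

1. Target: the 7-O-ether of isofraxidin 1 with a (2R,3R)-2,3-dihydroxy-3,7-dimethyloct-6-enyl chain (side-chain atoms primed, C1′ = OCH2); the strategic cut is C1′–C2′, ArOCH2–CH(OH).
2. C1′ half: 1 is O-alkylated with the bromomethyl pinacol boronate 2 to the (aryloxymethyl)boronate 3; boron is a temporary activating group on C1′ and leaves as the C2′ hydroxyl.
3. C2′–C8′ half: 6-methylhept-5-en-2-one 4 gives the (R)-oxirane 5 by catalytic asymmetric Corey–Chaykovsky epoxidation (sets C3′); 5 is lithiated at its ring CH2, the future C2′.
4. Enabling feature: the three-membered ring O–C2′–C3′ of 5. Its C2′–H can be lithiated, its strained C2′–O bond is the leaving group for the boron-to-carbon 1,2-shift of CH2OAr, and its oxygen stays on C3′ as the tertiary OH. One operation therefore makes the C1′–C2′ bond, the C2′ stereocentre and both hydroxyls.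
5. Rings: the coumarin bicycle is bought intact in 1 and no ring of the target is formed; the oxirane, a temporary ring, is made in step 2 and opened in step 3.

Key step: step 3

Remark 1: (R)-LaLi3tris(binaphthoxide) is assumed to deliver the methylene to the carbonyl face of 4 that gives (R)-5; if the sense is the opposite, the (S)-catalyst is used.
Remark 2: in the fallback for step 3 the (R)-sulfinyl group is assumed to induce the configuration drawn at the chlorine-bearing carbon; if the induction is the opposite, the (S)-sulfoxide is used.

**Route**

Step 1
Reactants: 1 isofraxidin (7-hydroxy-6,8-dimethoxy-2H-chromen-2-one); 2 2-(bromomethyl)-4,4,5,5-tetramethyl-1,3,2-dioxaborolane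
Product: 3 6,8-dimethoxy-7-[(4,4,5,5-tetramethyl-1,3,2-dioxaborolan-2-yl)methoxy]-2H-chromen-2-one
Conditions: K2CO3, MeCN, 60 °C
Reagents that add atoms: none
Why: Williamson-type O-alkylation in which the phenoxide of 1, its only acidic site, displaces bromide from the α-bromomethyl boronate (directly or through a boron-ate complex and 1,2-shift of oxygen), the standard entry to aryloxymethyl pinacol boronates; the lactone and the B–O bonds should tolerate carbonate in MeCN, and no stereocentre is involved.

Step 2
Reactants: 4 6-methylhept-5-en-2-one
Product: 5 (R)-2-methyl-2-(4-methylpent-3-en-1-yl)oxirane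
Conditions: Me3S(O)I, NaH (ylide preformed), (R)-LaLi3tris(binaphthoxide) (5 mol %), tris(2,4,6-trimethoxyphenyl)phosphine oxide (5 mol %), 5 Å MS, THF, rt
Reagents that add atoms: trimethylsulfoxonium iodide, C[S+](C)(C)=O.[I-]
Why: Catalytic asymmetric Corey–Chaykovsky epoxidation: the chiral La/Li binaphthoxide complex binds ylide and methyl ketone together and delivers the methylene to one carbonyl face, a reaction class that gives 2,2-disubstituted terminal epoxides from methyl ketones with high enantioselectivity, so C3′ is set here by the catalyst while the remote trisubstituted alkene is inert to the nucleophilic ylide.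

Step 3
Reactants: 5 (R)-2-methyl-2-(4-methylpent-3-en-1-yl)oxirane; 3 6,8-dimethoxy-7-[(4,4,5,5-tetramethyl-1,3,2-dioxaborolan-2-yl)methoxy]-2H-chromen-2-one
Product: 9 target, via oxiranyllithium 6 (not isolated), via lithium boronate complex 7 (not isolated), via hydroxy boronic ester 8 (not isolated)
Conditions: 5 (2 equiv), s-BuLi (1.8 equiv), TMEDA, Et2O–hexane, −90 °C; 3 (1 equiv) in THF, −90 → −40 °C; AcOH, → 0 °C; NaBO3·4H2O, THF–H2O, 0 °C → rt; work-up at pH 5
Reagents that add atoms: sodium perborate (used as the tetrahydrate), [Na+].[O-]OB=O
Why: s-BuLi/TMEDA bound to the oxirane oxygen removes the ring C–H that lies syn to the C3′ methyl group (anti to the homoprenyl chain) and gives the configurationally stable oxiranyllithium 6, which adds to the vacant p-orbital on boron of 3 with retention to give the boronate 7; the CH2OAr group then shifts from boron to C2′ anti-periplanar to the strained C2′–O bond (1,2-metallate rearrangement with inversion at C2′, completed by protonation of the oxirane oxygen with AcOH), so that the ring oxygen remains on C3′ as the tertiary hydroxyl and boron sits on C2′ in 8, and perborate replaces boron by hydroxyl with retention. The closest known reaction type is the lithiation–borylation homologation of pinacol boronic esters with α-lithiated terminal epoxides, which gives syn-1,2-diols after oxidation; here it is applied to a 2,2-disubstituted oxirane and an aryloxymethyl boronate. No ring is closed: the oxirane is a temporary ring that is opened, and the coumarin is untouched. C3′ is taken over unchanged from 5 because its C–O bond is never broken, and the new centre C2′ is fixed by the site of lithiation, which the retention–inversion–retention sequence converts into the 2R configuration (lithium syn to CH3 gives the 2R,3R diol). The step needs two selectivities: lithiation on the methyl face of the oxirane instead of the chain face, for which the only handle is the smaller size of CH3 compared with CH2CH2CH=CMe2 next to the oxygen-bound base at −90 °C (the C2′ epimer, a diastereomer, would be removed by chromatography), and capture of 6 at boron instead of at the lactone carbonyl or C4 of the coumarin, which the very fast ate-complex formation of an unhindered primary pinacol boronate at −90 °C and the use of s-BuLi as the limiting reagent (no free alkyllithium when 3 is added) should secure.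

**Compound list**

1 | isofraxidin (7-hydroxy-6,8-dimethoxy-2H-chromen-2-one) | COc1cc2ccc(=O)oc2c(OC)c1O | starting material
2 | 2-(bromomethyl)-4,4,5,5-tetramethyl-1,3,2-dioxaborolane | BrCB1OC(C)(C)C(C)(C)O1 | starting material
3 | 6,8-dimethoxy-7-[(4,4,5,5-tetramethyl-1,3,2-dioxaborolan-2-yl)methoxy]-2H-chromen-2-one | COc1cc2ccc(=O)oc2c(OC)c1OCB1OC(C)(C)C(C)(C)O1 | intermediate
4 | 6-methylhept-5-en-2-one | CC(=O)CCC=C(C)C | starting material
5 | (R)-2-methyl-2-(4-methylpent-3-en-1-yl)oxirane | C[C@@]1(CCC=C(C)C)CO1 | intermediate
6 | [(2R,3R)-3-methyl-3-(4-methylpent-3-en-1-yl)oxiran-2-yl]lithium (lithium syn to the C3 methyl) | [Li][C@H]1O[C@]1(C)CCC=C(C)C | intermediate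
7 | lithium boronate complex: pinacolato boron bearing the CH2O-isofraxidin group and the oxiran-2-yl group of 6 (configuration of 6 retained) | [Li+].COc1cc2ccc(=O)oc2c(OC)c1OC[B-]1([C@H]2O[C@]2(C)CCC=C(C)C)OC(C)(C)C(C)(C)O1 | intermediate
8 | 7-{[(2R,3R)-3-hydroxy-3,7-dimethyl-2-(4,4,5,5-tetramethyl-1,3,2-dioxaborolan-2-yl)oct-6-en-1-yl]oxy}-6,8-dimethoxy-2H-chromen-2-one | COc1cc2ccc(=O)oc2c(OC)c1OC[C@@H](B1OC(C)(C)C(C)(C)O1)[C@](C)(O)CCC=C(C)C | intermediate
9 | 7-{[(2R,3R)-2,3-dihydroxy-3,7-dimethyloct-6-en-1-yl]oxy}-6,8-dimethoxy-2H-chromen-2-one | COc1cc2ccc(=O)oc2c(OC)c1OC[C@@H](O)[C@](C)(O)CCC=C(C)C | target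

**Step count and risks**

Total step count: 3. Longest linear sequence: 2 steps (4 → 5 → 9, or 1 → 3 → 9).

Steps most likely to fail:

1. Step 3. The base may discriminate poorly between the two diastereotopic ring hydrogens of 5 (methyl face against chain face), which would erode the configuration at C2′. The lithiated oxirane or residual base may also add to the coumarin lactone instead of to boron. A third leak is B–O syn-elimination of the β-oxido boronate before it is protonated. Fallback (sets out from 4, comes back at 6): the lithium is placed by sulfoxide–lithium exchange on a stereodefined oxirane instead of by deprotonation. The carbanion of (R)-chloromethyl p-tolyl sulfoxide (LDA, THF, −78 °C) is added to 4. The sulfinyl group should control the chlorine-bearing carbon, and the two carbinol epimers are separated by chromatography; the wanted one is the chlorohydrin (1R,2R)-1-chloro-2,6-dimethyl-1-[(R)-(4-methylphenyl)sulfinyl]hept-5-en-2-ol F1. t-BuOK closes it, with inversion at the C–Cl carbon, to the sulfinyl oxirane (2R,3R)-3-methyl-3-(4-methylpent-3-en-1-yl)-2-[(R)-(4-methylphenyl)sulfinyl]oxirane F2, in which sulfur is syn to the C3 methyl. t-BuLi in THF at −100 °C exchanges the sulfinyl group for lithium with retention and should give 6 free of amine base and of its epimer; 3 is then added and the sequence finished as in step 3.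

2. Step 2. Enantioface discrimination may be insufficient for a ketone whose two substituents are both unbranched (CH3 against CH2CH2R), or the induction may have the wrong sense. Fallback (sets out from 4, comes back at 5): resolution instead of asymmetric catalysis. Uncatalysed Corey–Chaykovsky reaction of 4 (Me3S(O)I, NaH, DMSO) gives the racemic 2-methyl-2-(4-methylpent-3-en-1-yl)oxirane F3. Kinetic resolution by ring opening with TMSN3 under a chiral (salen)Cr(III) azide complex follows; the catalyst enantiomer is chosen so that the (S)-oxirane is consumed as the azido silyl ether (S)-[(1-azido-2,6-dimethylhept-5-en-2-yl)oxy]trimethylsilane F4. Unreacted (R)-5 is separated by distillation.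

3. Step 1. The doubly ortho-substituted phenoxide may alkylate slowly, and the α-aryloxy boronate may suffer hydrolysis or protodeboronation during the basic reaction or on silica. Fallback (sets out from 1, comes back at 3): 1 is alkylated with potassium (bromomethyl)trifluoroborate (Cs2CO3, DMF), an SN2 reaction at a tetracoordinate boron reagent, to give the crystalline potassium {[(6,8-dimethoxy-2-oxo-2H-chromen-7-yl)oxy]methyl}trifluoroborate F5. This is purified by recrystallisation and converted with pinacol and TMSCl in MeCN into 3.

**Further compounds**

F1 | step 3 | (1R,2R)-1-chloro-2,6-dimethyl-1-[(R)-(4-methylphenyl)sulfinyl]hept-5-en-2-ol | Cl[C@H]([C@](C)(O)CCC=C(C)C)[S@](=O)c1ccc(C)cc1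
F2 | step 3 | (2R,3R)-3-methyl-3-(4-methylpent-3-en-1-yl)-2-[(R)-(4-methylphenyl)sulfinyl]oxirane | Cc1ccc(cc1)[S@@](=O)[C@H]1O[C@]1(C)CCC=C(C)C
F3 | step 2 | racemic 2-methyl-2-(4-methylpent-3-en-1-yl)oxirane | CC1(CCC=C(C)C)CO1
F4 | step 2 | (S)-[(1-azido-2,6-dimethylhept-5-en-2-yl)oxy]trimethylsilane | C[C@](O[Si](C)(C)C)(CCC=C(C)C)CN=[N+]=[N-]
F5 | step 1 | potassium {[(6,8-dimethoxy-2-oxo-2H-chromen-7-yl)oxy]methyl}trifluoroborate | [K+].COc1cc2ccc(=O)oc2c(OC)c1OC[B-](F)(F)F
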